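**Plan**

- Retrosynthesis cuts, in order: the two phenolic O–Si bonds; C4–C4a of ring C (a C4a aryllithium adding to a C4 Weinreb amide); the O1–C2 aryl ether (Mitsunobu); the two aryl–prenyl bonds at C6 and C3′ (Stille); C2–C3 (hydroxymethylation of a ring B arylacetyl imide).
- Forward: rings A and B are bought as benzene rings. The ring A phenol (3 steps from 4-bromoresorcinol) and the ring B β-hydroxy Weinreb amide (5 steps from 3-bromo-4-hydroxyphenylacetic acid) are joined through O1–C2. Ring C is the only ring formed and is closed in the penultimate step; both silyl ethers are then removed.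
- Enabling feature: ring A is a resorcinol in which C4a is ortho to O1 and para to the C7 oxygen. 4-Bromoresorcinol carries bromine on exactly this carbon, so the acyl site is marked from the first step, and the O1–C2–C3–C4 tether holds the acyl carbon for a 6-exo-trig attack by a C4a carbanion. The other activated carbon, C6 (para to O1), takes iodine and then prenyl.
- Why a carbanion closure and not an acylium closure: both prenyl groups are acid-labile and the C3–H next to the new ketone is base-labile. The halogen–lithium route uses no acid, and the ketone exists only as an N,O-chelated tetrahedral adduct until a cold acidic quench.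
- Stereochemistry: C3 (S; C4 > C2 > C1′ > H) is the only stereocentre. It is set in step 6 by the (R)-4-benzyloxazolidinone auxiliary (titanium Z-enolate, attack anti to benzyl) and is never a reacting centre afterwards.

Key step: step 10

**Route**

Step 1
Reactants: 1 4-bromobenzene-1,3-diol (4-bromoresorcinol)
Product: 2 2-bromo-5-[(triisopropylsilyl)oxy]phenol
Conditions: TIPSCl (1.0 equiv), imidazole (2.2 equiv), CH2Cl2–DMF, −10 to 0 °C
Reagents that add atoms: triisopropylsilyl chloride, CC(C)[Si](Cl)(C(C)C)C(C)C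
Why: Silylation with a bulky silyl chloride is sterically controlled, so the unhindered hydroxyl para to bromine should react in preference to the hydroxyl that is ortho to bromine, shielded and hydrogen-bonded (regioselective phenol monosilylation).

Step 2
Reactants: 2 2-bromo-5-[(triisopropylsilyl)oxy]phenol
Product: 3 2-bromo-4-iodo-5-[(triisopropylsilyl)oxy]phenol
Conditions: NIS (1.05 equiv), MeCN, 0 °C, dark
Reagents that add atoms: N-iodosuccinimide, O=C1CCC(=O)N1I
Why: Electrophilic aromatic iodination should go para to the free hydroxyl, the only doubly activated carbon that is not flanked by two oxygen substituents; this carbon is the future C6.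

Step 3
Reactants: 3 2-bromo-4-iodo-5-[(triisopropylsilyl)oxy]phenol
Product: 4 2-bromo-4-(3-methylbut-2-en-1-yl)-5-[(triisopropylsilyl)oxy]phenol
Conditions: tributyl(3-methylbut-2-en-1-yl)stannane (1.3 equiv), Pd(PPh3)4 (5 mol%), degassed DMF, 70 °C
Reagents that add atoms: tributyl(3-methylbut-2-en-1-yl)stannane, CCCC[Sn](CCCC)(CCCC)CC=C(C)C
Why: In this Stille coupling zerovalent palladium inserts into C–I much faster than into C–Br, and the prenylstannane should deliver the linear 3-methylbut-2-enyl group under neutral conditions that spare the phenol, the silyl ether and the bromine needed for step 10.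

Step 4
Reactants: 5 2-(3-bromo-4-hydroxyphenyl)acetic acid
Product: 7 2-{3-bromo-4-[(triisopropylsilyl)oxy]phenyl}acetic acid, via silyl ester 6 (not isolated)
Conditions: TIPSCl (2.3 equiv), imidazole (5 equiv), DMF, rt; then AcOH–THF–H2O, rt
Reagents that add atoms: triisopropylsilyl chloride, CC(C)[Si](Cl)(C(C)C)C(C)C
Why: Silyl chloride and imidazole silylate both the phenol and the acid, and the silyl ester is far more labile than the hindered aryl silyl ether, so aqueous acetic acid should hydrolyse it selectively.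

Step 5
Reactants: 7 2-{3-bromo-4-[(triisopropylsilyl)oxy]phenyl}acetic acid; 8 (R)-4-benzyl-1,3-oxazolidin-2-one
Product: 10 (R)-4-benzyl-3-(2-{3-bromo-4-[(triisopropylsilyl)oxy]phenyl}acetyl)-1,3-oxazolidin-2-one, via mixed pivalic anhydride 9 (not isolated)
Conditions: PivCl, Et3N, THF, −20 °C; then LiCl, 8, −20 °C to rt
Reagents that add atoms: none
Why: N-Acylation of the oxazolidinone by the mixed pivalic anhydride in the presence of LiCl and Et3N is the standard mild attachment of an Evans auxiliary and leaves the aryl silyl ether and aryl bromide untouched.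

Step 6
Reactants: 10 (R)-4-benzyl-3-(2-{3-bromo-4-[(triisopropylsilyl)oxy]phenyl}acetyl)-1,3-oxazolidin-2-one
Product: 12 (R)-4-benzyl-3-[(2S)-2-{3-bromo-4-[(triisopropylsilyl)oxy]phenyl}-3-hydroxypropanoyl]-1,3-oxazolidin-2-one, via chlorotitanium Z-enolate 11 (not isolated)
Conditions: TiCl4 (1.05 equiv), i-Pr2NEt (1.1 equiv), CH2Cl2, 0 °C; then s-trioxane (1.2 equiv), TiCl4 (1.05 equiv), 0 °C; aq NH4Cl
Reagents that add atoms: 1,3,5-trioxane, C1OCOCO1
Why: In this Evans titanium-enolate hydroxymethylation the chelated Z-enolate should be attacked by TiCl4-activated formaldehyde on the face anti to the benzyl group of the (R)-auxiliary, which sets the future C3 as S; no alkene is present yet, so the Lewis acid has nothing else to attack.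

Step 7
Reactants: 12 (R)-4-benzyl-3-[(2S)-2-{3-bromo-4-[(triisopropylsilyl)oxy]phenyl}-3-hydroxypropanoyl]-1,3-oxazolidin-2-one
Product: 13 (2S)-2-{3-bromo-4-[(triisopropylsilyl)oxy]phenyl}-3-hydroxy-N-methoxy-N-methylpropanamide
Conditions: MeONHMe·HCl (3 equiv), AlMe3 (3 equiv), CH2Cl2, −20 to 0 °C; Rochelle salt work-up
Reagents that add atoms: N,O-dimethylhydroxylamine hydrochloride, CNOC.Cl
Why: Weinreb transamidation with the aluminium amide is directed by the β-hydroxyl to the exocyclic carbonyl, so the auxiliary should be released for recovery under weakly basic conditions that do not enolise the α-aryl stereocentre.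

Step 8
Reactants: 13 (2S)-2-{3-bromo-4-[(triisopropylsilyl)oxy]phenyl}-3-hydroxy-N-methoxy-N-methylpropanamide
Product: 14 (2S)-3-hydroxy-N-methoxy-N-methyl-2-{3-(3-methylbut-2-en-1-yl)-4-[(triisopropylsilyl)oxy]phenyl}propanamide
Conditions: tributyl(3-methylbut-2-en-1-yl)stannane (1.5 equiv), Pd(PPh3)4 (10 mol%), degassed DMF, 95 °C
Reagents that add atoms: tributyl(3-methylbut-2-en-1-yl)stannane, CCCC[Sn](CCCC)(CCCC)CC=C(C)C
Why: Stille prenylation of the aryl bromide is neutral and base-free, so the free alcohol, the Weinreb amide and the stereocentre should survive; the prenyl group is introduced only after the Lewis-acid step 6 is over.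

Step 9
Reactants: 14 (2S)-3-hydroxy-N-methoxy-N-methyl-2-{3-(3-methylbut-2-en-1-yl)-4-[(triisopropylsilyl)oxy]phenyl}propanamide; 4 2-bromo-4-(3-methylbut-2-en-1-yl)-5-[(triisopropylsilyl)oxy]phenol
Product: 15 (2S)-3-{2-bromo-4-(3-methylbut-2-en-1-yl)-5-[(triisopropylsilyl)oxy]phenoxy}-N-methoxy-N-methyl-2-{3-(3-methylbut-2-en-1-yl)-4-[(triisopropylsilyl)oxy]phenyl}propanamide
Conditions: PPh3, DIAD, toluene–THF, 0 °C to rt
Reagents that add atoms: none
Why: Mitsunobu etherification displaces the primary carbinol carbon with the acidic ortho-bromophenol, so the stereocentre is not a reacting centre, and the low kinetic C–H acidity of the α,α-disubstituted tertiary amide (allylic 1,3-strain in its enolate) should disfavour elimination to the acrylamide.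

Step 10
Reactants: 15 (2S)-3-{2-bromo-4-(3-methylbut-2-en-1-yl)-5-[(triisopropylsilyl)oxy]phenoxy}-N-methoxy-N-methyl-2-{3-(3-methylbut-2-en-1-yl)-4-[(triisopropylsilyl)oxy]phenyl}propanamide
Product: 18 (3S)-6-(3-methylbut-2-en-1-yl)-3-{3-(3-methylbut-2-en-1-yl)-4-[(triisopropylsilyl)oxy]phenyl}-7-[(triisopropylsilyl)oxy]-2,3-dihydro-4H-chromen-4-one, via aryllithium 16 (not isolated), via lithium hemiaminal chelate 17 (not isolated)
Conditions: t-BuLi (2.1 equiv), THF, −78 °C, 20 min; AcOH in THF at −78 °C, then aq NH4Cl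
Reagents that add atoms: none
Why: Bromine–lithium exchange at C4a (the second equivalent of t-BuLi destroys the tert-butyl bromide formed) gives aryllithium 16, which adds to the Weinreb carbonyl to give the five-membered N-methoxy lithium chelate 17; this survives until the cold acetic acid quench and only then collapses to the ketone. The closest known reaction type is the Parham cyclization, the cycloacylation of an aryllithium made by halogen–metal exchange onto a tethered N-methoxy-N-methylamide, which is established for benzo-fused cyclic ketones. Ring C closes in the 6-exo-trig mode. No new stereocentre remains in the product, since the hemiaminal carbon of 17 is lost on collapse, and C3 should be carried through unchanged because the ketone exists only as the tetrahedral chelate while strong base is present and is released in the presence of nothing more basic than N,O-dimethylhydroxylamine and acetate. The step needs site selectivity, which the position of the bromine secures without any acid that would attack the prenyl groups, and it needs exchange and carbonyl addition to outrun deprotonation of C3–H, which the fast alkoxy-assisted exchange at −78 °C, the chelation-assisted addition and the low kinetic acidity of the α,α-disubstituted tertiary amide should secure. Both silyl ethers are para or remote to the lithiated carbon, so silyl migration to carbon is not possible.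

Step 11
Reactants: 18 (3S)-6-(3-methylbut-2-en-1-yl)-3-{3-(3-methylbut-2-en-1-yl)-4-[(triisopropylsilyl)oxy]phenyl}-7-[(triisopropylsilyl)oxy]-2,3-dihydro-4H-chromen-4-one
Product: 19 (3S)-7-hydroxy-3-[4-hydroxy-3-(3-methylbut-2-en-1-yl)phenyl]-6-(3-methylbut-2-en-1-yl)-2,3-dihydro-4H-chromen-4-one
Conditions: TBAF (2.5 equiv), AcOH (3 equiv), THF, 0 °C; chromatography on untreated silica
Reagents that add atoms: none
Why: Fluoride cleaves both aryl silyl ethers, and the acetic acid buffer protonates the phenoxides as they form, so the base-labile C3–H should not be enolised and the prenyl groups see no strong acid.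

**Compound list**

1 | 4-bromobenzene-1,3-diol (4-bromoresorcinol) | Oc1ccc(Br)c(O)c1 | starting material
2 | 2-bromo-5-[(triisopropylsilyl)oxy]phenol | CC(C)[Si](Oc1ccc(Br)c(O)c1)(C(C)C)C(C)C | intermediate
3 | 2-bromo-4-iodo-5-[(triisopropylsilyl)oxy]phenol | CC(C)[Si](Oc1cc(O)c(Br)cc1I)(C(C)C)C(C)C | intermediate
4 | 2-bromo-4-(3-methylbut-2-en-1-yl)-5-[(triisopropylsilyl)oxy]phenol | CC(C)=CCc1cc(Br)c(O)cc1O[Si](C(C)C)(C(C)C)C(C)C | intermediate
5 | 2-(3-bromo-4-hydroxyphenyl)acetic acid | OC(=O)Cc1ccc(O)c(Br)c1 | starting material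
6 | triisopropylsilyl 2-{3-bromo-4-[(triisopropylsilyl)oxy]phenyl}acetate | CC(C)[Si](OC(=O)Cc1ccc(O[Si](C(C)C)(C(C)C)C(C)C)c(Br)c1)(C(C)C)C(C)C | intermediate
7 | 2-{3-bromo-4-[(triisopropylsilyl)oxy]phenyl}acetic acid | OC(=O)Cc1ccc(O[Si](C(C)C)(C(C)C)C(C)C)c(Br)c1 | intermediate
8 | (R)-4-benzyl-1,3-oxazolidin-2-one | O=C1N[C@H](Cc2ccccc2)CO1 | starting material
9 | 2-{3-bromo-4-[(triisopropylsilyl)oxy]phenyl}acetic pivalic anhydride | CC(C)(C)C(=O)OC(=O)Cc1ccc(O[Si](C(C)C)(C(C)C)C(C)C)c(Br)c1 | intermediate
10 | (R)-4-benzyl-3-(2-{3-bromo-4-[(triisopropylsilyl)oxy]phenyl}acetyl)-1,3-oxazolidin-2-one | O=C(Cc1ccc(O[Si](C(C)C)(C(C)C)C(C)C)c(Br)c1)N1[C@H](Cc2ccccc2)COC1=O | intermediate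
11 | trichlorotitanium Z-enolate of 10 | Cl[Ti](Cl)(Cl)O/C(=C\c1ccc(O[Si](C(C)C)(C(C)C)C(C)C)c(Br)c1)N1[C@H](Cc2ccccc2)COC1=O | intermediate
12 | (R)-4-benzyl-3-[(2S)-2-{3-bromo-4-[(triisopropylsilyl)oxy]phenyl}-3-hydroxypropanoyl]-1,3-oxazolidin-2-one | O=C([C@H](CO)c1ccc(O[Si](C(C)C)(C(C)C)C(C)C)c(Br)c1)N1[C@H](Cc2ccccc2)COC1=O | intermediate
13 | (2S)-2-{3-bromo-4-[(triisopropylsilyl)oxy]phenyl}-3-hydroxy-N-methoxy-N-methylpropanamide | CON(C)C(=O)[C@H](CO)c1ccc(O[Si](C(C)C)(C(C)C)C(C)C)c(Br)c1 | intermediate
14 | (2S)-3-hydroxy-N-methoxy-N-methyl-2-{3-(3-methylbut-2-en-1-yl)-4-[(triisopropylsilyl)oxy]phenyl}propanamide | CON(C)C(=O)[C@H](CO)c1ccc(O[Si](C(C)C)(C(C)C)C(C)C)c(CC=C(C)C)c1 | intermediate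
15 | (2S)-3-{2-bromo-4-(3-methylbut-2-en-1-yl)-5-[(triisopropylsilyl)oxy]phenoxy}-N-methoxy-N-methyl-2-{3-(3-methylbut-2-en-1-yl)-4-[(triisopropylsilyl)oxy]phenyl}propanamide | CON(C)C(=O)[C@H](COc1cc(O[Si](C(C)C)(C(C)C)C(C)C)c(CC=C(C)C)cc1Br)c1ccc(O[Si](C(C)C)(C(C)C)C(C)C)c(CC=C(C)C)c1 | intermediate
16 | aryllithium from 15 (lithium in place of bromine at the future C4a) | CON(C)C(=O)[C@H](COc1cc(O[Si](C(C)C)(C(C)C)C(C)C)c(CC=C(C)C)cc1[Li])c1ccc(O[Si](C(C)C)(C(C)C)C(C)C)c(CC=C(C)C)c1 | intermediate
17 | lithium alkoxide of the (3S)-4-[methoxy(methyl)amino]chroman-4-ol (tetrahedral adduct; C4 configuration not defined) | CC(C)=CCc1cc([C@H]2COc3cc(O[Si](C(C)C)(C(C)C)C(C)C)c(CC=C(C)C)cc3C2(O[Li])N(C)OC)ccc1O[Si](C(C)C)(C(C)C)C(C)C | intermediate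
18 | (3S)-6-(3-methylbut-2-en-1-yl)-3-{3-(3-methylbut-2-en-1-yl)-4-[(triisopropylsilyl)oxy]phenyl}-7-[(triisopropylsilyl)oxy]-2,3-dihydro-4H-chromen-4-one | CC(C)=CCc1cc([C@H]2COc3cc(O[Si](C(C)C)(C(C)C)C(C)C)c(CC=C(C)C)cc3C2=O)ccc1O[Si](C(C)C)(C(C)C)C(C)C | intermediate
19 | (3S)-7-hydroxy-3-[4-hydroxy-3-(3-methylbut-2-en-1-yl)phenyl]-6-(3-methylbut-2-en-1-yl)-2,3-dihydro-4H-chromen-4-one | CC(C)=CCc1cc([C@H]2COc3cc(O)c(CC=C(C)C)cc3C2=O)ccc1O | target

**Totals and risks**

Total step count: 11. Longest linear sequence: 8 steps (steps 4 to 11, from 5).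

Step 10. The risk is proton transfer from C3–H to the aryllithium in competition with ring closure, which would cause protodebromination, loss of the ring A phenoxide by elimination, or erosion of the C3 configuration. The fallback moves the closure to the aldehyde oxidation level and to a non-basic organochromium nucleophile. Compound 15 would be reduced with i-Bu2AlH (THF, −78 °C) to (2S)-3-{2-bromo-4-(3-methylbut-2-en-1-yl)-5-[(triisopropylsilyl)oxy]phenoxy}-2-{3-(3-methylbut-2-en-1-yl)-4-[(triisopropylsilyl)oxy]phenyl}propanal F1. This would be cyclised at once under Nozaki–Hiyama–Kishi conditions (CrCl2 in excess, NiCl2 as catalyst, DMF, rt to 50 °C) to (3S)-6-(3-methylbut-2-en-1-yl)-3-{3-(3-methylbut-2-en-1-yl)-4-[(triisopropylsilyl)oxy]phenyl}-7-[(triisopropylsilyl)oxy]-3,4-dihydro-2H-chromen-4-ol F2, expected as a mixture of C4 epimers. Oxidation with Dess–Martin periodinane (CH2Cl2, solid NaHCO3) would return the route at 18.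

Step 9. The risk is elimination of the phosphonium-activated primary alcohol to the 2-arylacrylamide under the basic hydrazide anion, together with slow capture by the hindered ortho-bromophenoxide. The fallback is a two-stage Williamson etherification with no phosphonium species and no base stronger than the phenoxide. Compound 14 would be converted (Tf2O, 2,6-lutidine, CH2Cl2, −78 °C) into (2S)-3-[methoxy(methyl)amino]-2-{3-(3-methylbut-2-en-1-yl)-4-[(triisopropylsilyl)oxy]phenyl}-3-oxopropyl trifluoromethanesulfonate F3. This would be displaced cold (−40 to 0 °C, THF) by the potassium phenoxide of 4, pre-formed with KN(SiMe3)2, to return at 15.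

Step 8. The risk is sluggish oxidative addition of zerovalent palladium into the hindered, electron-rich C–Br bond ortho to the silyl ether, and allylic transposition in the coupling that would give the 1,1-dimethylallyl isomer. The fallback separates C–C coupling from construction of the trisubstituted alkene. Compound 13 would be coupled with allyltributylstannane (Pd(PPh3)4, DMF, 90 °C), which has no regiochemical ambiguity and transmetalates faster, to give (2S)-3-hydroxy-N-methoxy-N-methyl-2-{3-(prop-2-en-1-yl)-4-[(triisopropylsilyl)oxy]phenyl}propanamide F4. Cross-metathesis with excess 2-methylbut-2-ene (second-generation Grubbs catalyst RuCl2(H2IMes)(PCy3)(=CHPh), CH2Cl2, 40 °C) would then turn allyl into prenyl and return at 14.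

Further compounds
F1 | step 10 | (2S)-3-{2-bromo-4-(3-methylbut-2-en-1-yl)-5-[(triisopropylsilyl)oxy]phenoxy}-2-{3-(3-methylbut-2-en-1-yl)-4-[(triisopropylsilyl)oxy]phenyl}propanal | O=C[C@H](COc1cc(O[Si](C(C)C)(C(C)C)C(C)C)c(CC=C(C)C)cc1Br)c1ccc(O[Si](C(C)C)(C(C)C)C(C)C)c(CC=C(C)C)c1
F2 | step 10 | (3S)-6-(3-methylbut-2-en-1-yl)-3-{3-(3-methylbut-2-en-1-yl)-4-[(triisopropylsilyl)oxy]phenyl}-7-[(triisopropylsilyl)oxy]-3,4-dihydro-2H-chromen-4-ol (both C4 epimers) | CC(C)=CCc1cc([C@H]2COc3cc(O[Si](C(C)C)(C(C)C)C(C)C)c(CC=C(C)C)cc3C2O)ccc1O[Si](C(C)C)(C(C)C)C(C)C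
F3 | step 9 | (2S)-3-[methoxy(methyl)amino]-2-{3-(3-methylbut-2-en-1-yl)-4-[(triisopropylsilyl)oxy]phenyl}-3-oxopropyl trifluoromethanesulfonate | CON(C)C(=O)[C@H](COS(=O)(=O)C(F)(F)F)c1ccc(O[Si](C(C)C)(C(C)C)C(C)C)c(CC=C(C)C)c1
F4 | step 8 | (2S)-3-hydroxy-N-methoxy-N-methyl-2-{3-(prop-2-en-1-yl)-4-[(triisopropylsilyl)oxy]phenyl}propanamide | CON(C)C(=O)[C@H](CO)c1ccc(O[Si](C(C)C)(C(C)C)C(C)C)c(CC=C)c1
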